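**Retrosynthetic overview**

1. Target 21 ⇐ bromohydrin formation across C2=C3 of (4S,6R)-10-bromo-α-chamigrene 20 ⇐ methylation of the C7 enol triflate of spiro ketone 18.
2. 18 ⇐ oxidative decarboxylation and semipinacol contraction of the cis-fused hydroxy acid 16: C5 shifts from C7 to C6, so ring B (C1–C6) arises from the cycloheptene C6–C1–C2=C3–C4–C5–C7.
3. 16 ⇐ ring-closing metathesis of a C6 allyl arm and a C7 3-methylbut-3-enyl arm ⇐ allylation and organocerium addition on the ring-A bromo β-keto ester 9.
4. 9 ⇐ bromonium/enol cyclisation (C6–C11 bond) of a hemiketal made from bromolactone 5 ⇐ L-glutamic acid, which supplies C10 and its bromine.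
5. Ring order: ring A, then the temporary seven-membered ring, then ring B by contraction. Enabling feature: C7 of ring A is an sp2 carbon bonded directly to the spiro atom C6, so it can serve for a time as a carbinol carbon that carries ring-B atom C5; a cation at C6 then pulls C5 across the C6–C7 bond and leaves C7 as the ketone from which the C7 methyl and C7=C8 are made.

Key step: step 10

Remark: atom labels in the text follow chamigrene numbering (ring B = C1–C6 with spiro atom C6; ring A = C6–C11 with methyl-bearing C7, bromo C10 and gem-dimethyl C11); systematic names carry their own locants.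

**Route**

Step 1
Reactants: 1 L-glutamic acid
Product: 2 (2S)-2-bromopentanedioic acid
Conditions: NaNO2, 48% aq HBr, −5 to 0 °C
Reagents that add atoms: hydrogen bromide, Br
Why: Diazotisation of the α-amino group and substitution by bromide should run through an α-lactone formed by the neighbouring carboxylate, so two inversions leave the stereocenter (the later C10) in the S configuration (diazotisation–halogenation of an α-amino acid with retention).

Step 2
Reactants: 2 (2S)-2-bromopentanedioic acid
Product: 3 dimethyl (2S)-2-bromopentanedioate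
Conditions: MeOH, H2SO4 (cat.), 40 °C
Reagents that add atoms: methanol, CO
Why: Fischer esterification converts both carboxyl groups under acidic conditions that neither enolise nor substitute the α-bromo stereocenter.

Step 3
Reactants: 3 dimethyl (2S)-2-bromopentanedioate
Product: 5 (5S)-5-bromo-6,6-dimethyloxan-2-one, via bromohydrin ester 4 (not isolated)
Conditions: MeMgBr (2.05 equiv), THF, −78 to −20 °C; H2O; then TsOH (cat.), CH2Cl2, rt
Reagents that add atoms: methylmagnesium bromide, C[Mg]Br
Why: The α-bromo ester is the more electrophilic carbonyl group and should take up two methyl groups at low temperature (Grignard addition), after which the tertiary alcohol closes onto the remaining ester under acid catalysis to the six-membered lactone; the stereocenter is not involved.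

Step 4
Reactants: 5 (5S)-5-bromo-6,6-dimethyloxan-2-one; 6 methyl acetate
Product: 8 methyl 2-[(5S)-5-bromo-2-hydroxy-6,6-dimethyloxan-2-yl]acetate, via lithium enolate 7 (not isolated)
Conditions: LiN(i-Pr)2, THF, −78 °C; then 5; AcOH, −78 °C
Reagents that add atoms: none
Why: Claisen-type addition of the ester enolate to the lactone carbonyl should stop at the tetrahedral stage at −78 °C, so the product is the cyclic hemiketal (both C2 epimers) of the δ-hydroxy β-keto ester, in which the ring oxygen stays on C11 and cannot displace the neighbouring bromide.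

Step 5
Reactants: 8 methyl 2-[(5S)-5-bromo-2-hydroxy-6,6-dimethyloxan-2-yl]acetate
Product: 9 methyl (3S)-3-bromo-2,2-dimethyl-6-oxocyclohexane-1-carboxylate
Conditions: SnCl4 (1.5 equiv), CH2Cl2, −78 to −20 °C; H2O work-up
Reagents that add atoms: none
Why: SnCl4 should ionise the tertiary C11–O bond with anchimeric help from bromine, so the C10–Br bond is never broken and C10 stays S, and the tin-chelated β-keto ester enol should close ring A through carbon at C11 because O-alkylation is reversible (Lewis acid cation–enol cyclisation of a β-keto ester, the bromine counterpart of the epoxide-initiated closure of the same ring); 9 is expected as C1 epimers and enol, all of which give the same enolate in step 6.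

Step 6
Reactants: 9 methyl (3S)-3-bromo-2,2-dimethyl-6-oxocyclohexane-1-carboxylate; 10 allyl methyl carbonate
Product: 11 methyl (1S,3S)-3-bromo-2,2-dimethyl-6-oxo-1-(prop-2-en-1-yl)cyclohexane-1-carboxylate
Conditions: Pd(PPh3)4 (5 mol %), THF, 40 °C
Reagents that add atoms: none
Why: Tsuji–Trost allylation: the π-allyl palladium complex should alkylate the β-keto ester enolate at C6 under neutral conditions, entering anti to the pseudo-axial methyl on C11 (allyl trans to the C10 bromine); this C6 configuration is temporary because C6 becomes planar in step 10, so both epimers would converge.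

Step 7
Reactants: 11 methyl (1S,3S)-3-bromo-2,2-dimethyl-6-oxo-1-(prop-2-en-1-yl)cyclohexane-1-carboxylate; 12 4-bromo-2-methylbut-1-ene
Product: 14 methyl (1S,3S,6R)-3-bromo-6-hydroxy-2,2-dimethyl-6-(3-methylbut-3-en-1-yl)-1-(prop-2-en-1-yl)cyclohexane-1-carboxylate, via Grignard reagent 13 (not isolated)
Conditions: 12, Mg, THF, rt; CeCl3, THF, −78 °C; then 11, −78 °C; H2O
Reagents that add atoms: none
Why: The weakly basic organocerium reagent (Grignard-type 1,2-addition) should add to the C7 ketone from the equatorial direction because the axial path is blocked by the syn-axial methyl on C11, which puts the new C7–C5 bond trans and the hydroxyl cis to the C10 bromine and leaves the hindered ester untouched.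

Step 8
Reactants: 14 methyl (1S,3S,6R)-3-bromo-6-hydroxy-2,2-dimethyl-6-(3-methylbut-3-en-1-yl)-1-(prop-2-en-1-yl)cyclohexane-1-carboxylate
Product: 15 methyl (1S,7R,10S)-10-bromo-7-hydroxy-4,11,11-trimethylbicyclo[5.4.0]undec-3-ene-1-carboxylate
Conditions: second-generation Grubbs catalyst RuCl2(=CHPh)(H2IMes)(PCy3) (5 mol %), CH2Cl2, 40 °C
Reagents that add atoms: none
Why: Ring-closing metathesis of the monosubstituted and the 1,1-disubstituted alkene, held cis on neighbouring ring carbons, should close the seven-membered ring as the trisubstituted C2=C3 alkene with loss of ethene; no stereocenter is touched.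

Step 9
Reactants: 15 methyl (1S,7R,10S)-10-bromo-7-hydroxy-4,11,11-trimethylbicyclo[5.4.0]undec-3-ene-1-carboxylate
Product: 16 (1S,7R,10S)-10-bromo-7-hydroxy-4,11,11-trimethylbicyclo[5.4.0]undec-3-ene-1-carboxylic acid
Conditions: n-PrSLi, DMPU/THF, rt; then 1 M HCl
Reagents that add atoms: none
Why: SN2 demethylation at the O-methyl group by the thiolate avoids attack at a carbonyl flanked by two fully substituted carbons, and the neopentyl-type C10 bromide should resist substitution under these conditions.

Step 10
Reactants: 16 (1S,7R,10S)-10-bromo-7-hydroxy-4,11,11-trimethylbicyclo[5.4.0]undec-3-ene-1-carboxylic acid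
Product: 18 (4S,6S)-4-bromo-5,5,9-trimethylspiro[5.5]undec-8-en-1-one, via oxirane 17 (not isolated)
Conditions: constant-current electrolysis (graphite anode, Pt cathode, undivided cell), 2,4,6-collidine, n-Bu4NPF6, CH2Cl2/(CF3)2CHOH 9:1, 0 °C; then BF3·OEt2 (20 mol %), 0 °C to rt
Reagents that add atoms: none
Why: Anodic oxidation of the carboxylate of 16 (Hofer–Moest conditions) should expel CO2 and, after a second electron transfer, place a tertiary carbocation exactly at C6, which the axial C7 hydroxyl traps as oxirane 17; BF3·OEt2 then reopens 17 at the strained, CMe2-flanked C6–O bond and C5 shifts from C7 to C6 while C7 becomes the ketone (semipinacol/Meinwald rearrangement). The closest known reactions are the anodic oxidation of β-hydroxy carboxylic acids to 1,2-shifted ketones, the electrochemical generation of hindered tertiary carbocations from carboxylic acids, and the acid-promoted contraction of ring-fusion epoxides and diols of fused bicycles to spiro ketones. Ring B is not closed by a cyclisation: it arises from the seven-membered ring C6–C1–C2–C3–C4–C5–C7 by a suprafacial [1,2]-alkyl shift that expels C7, a seven-to-six ring contraction. The new stereocenter C6 is controlled only by the configuration of C7: C5 migrates across the face on which it already sits, anti to the C7–O bond, so C5 ends trans and C1 cis to the C10 bromine, and the earlier configuration at C6 is erased at the cation stage. The step needs migration of C5 in preference to C8 (contraction of ring A), to proton loss and to transannular capture by the C2=C3 alkene; this should follow from the relief of cycloheptene strain on forming a cyclohexene, from the irreversible formation of the C7 carbonyl, and from the carboxyl group that fixes the site of ionisation.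

Step 11
Reactants: 18 (4S,6S)-4-bromo-5,5,9-trimethylspiro[5.5]undec-8-en-1-one
Product: 19 (4S,6S)-4-bromo-5,5,9-trimethylspiro[5.5]undeca-1,8-dien-1-yl trifluoromethanesulfonate
Conditions: KN(SiMe3)2, THF, −78 °C; PhNTf2, −78 to 0 °C; aq HCl work-up
Reagents that add atoms: N-phenylbis(trifluoromethanesulfonimide), O=S(=O)(N(c1ccccc1)S(=O)(=O)C(F)(F)F)C(F)(F)F
Why: The ketone can enolise only toward C8 because C6 is quaternary, so O-triflation of the potassium enolate should give a single enol triflate with the C7=C8 double bond.

Step 12
Reactants: 19 (4S,6S)-4-bromo-5,5,9-trimethylspiro[5.5]undeca-1,8-dien-1-yl trifluoromethanesulfonate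
Product: 20 (4S,6R)-4-bromo-1,5,5,9-tetramethylspiro[5.5]undeca-1,8-diene
Conditions: MeZnCl (1.5 equiv), Pd(PPh3)4 (5 mol %), THF, 0 °C to rt
Reagents that add atoms: methylzinc chloride, C[Zn]Cl
Why: Negishi coupling: zerovalent palladium should insert into the C(sp2)–OTf bond and not into the hindered secondary alkyl bromide, and transmetalation from zinc installs the C7 methyl group.

Step 13
Reactants: 20 (4S,6R)-4-bromo-1,5,5,9-tetramethylspiro[5.5]undeca-1,8-diene
Product: 21 (2R,3R,6R,10S)-2,10-dibromo-3,7,11,11-tetramethylspiro[5.5]undec-7-en-3-ol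
Conditions: NBS (1.05 equiv), acetone/H2O 4:1, 0 °C, dark
Reagents that add atoms: N-bromosuccinimide, BrN1C(=O)CCC1=O; water, O
Why: Bromohydrin formation: the bromonium ion should form on the unhindered C2=C3 alkene of ring B (C7=C8 is shielded by the spiro centre) from the face of the equatorial C11 arm, away from the axial C7 arm whose methyl roofs the other face, and water should open it anti at the tertiary C3 (Markovnikov), which sets C2 (R) and C3 (R) with bromine and hydroxyl trans.

**Compound list**

1 | L-glutamic acid | N[C@@H](CCC(O)=O)C(O)=O | starting material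
2 | (2S)-2-bromopentanedioic acid | OC(=O)CC[C@H](Br)C(O)=O | intermediate
3 | dimethyl (2S)-2-bromopentanedioate | COC(=O)CC[C@H](Br)C(=O)OC | intermediate
4 | methyl (4S)-4-bromo-5-hydroxy-5-methylhexanoate (formed as its magnesium alkoxide, not isolated) | COC(=O)CC[C@H](Br)C(C)(C)O | intermediate
5 | (5S)-5-bromo-6,6-dimethyloxan-2-one | O=C1CC[C@H](Br)C(C)(C)O1 | intermediate
6 | methyl acetate | COC(C)=O | starting material
7 | lithium 1-methoxyethen-1-olate (not isolated) | [Li+].[O-]C(=C)OC | intermediate
8 | methyl 2-[(5S)-5-bromo-2-hydroxy-6,6-dimethyloxan-2-yl]acetate (both C2 epimers) | COC(=O)CC1(O)CC[C@H](Br)C(C)(C)O1 | intermediate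
9 | methyl (3S)-3-bromo-2,2-dimethyl-6-oxocyclohexane-1-carboxylate (C1 epimers and enol) | COC(=O)C1C(=O)CC[C@H](Br)C1(C)C | intermediate
10 | allyl methyl carbonate | C=CCOC(=O)OC | starting material
11 | methyl (1S,3S)-3-bromo-2,2-dimethyl-6-oxo-1-(prop-2-en-1-yl)cyclohexane-1-carboxylate | COC(=O)[C@]1(CC=C)C(=O)CC[C@H](Br)C1(C)C | intermediate
12 | 4-bromo-2-methylbut-1-ene | CC(=C)CCBr | starting material
13 | (3-methylbut-3-en-1-yl)magnesium bromide (not isolated) | CC(=C)CC[Mg]Br | intermediate
14 | methyl (1S,3S,6R)-3-bromo-6-hydroxy-2,2-dimethyl-6-(3-methylbut-3-en-1-yl)-1-(prop-2-en-1-yl)cyclohexane-1-carboxylate | COC(=O)[C@]1(CC=C)[C@@](O)(CCC(C)=C)CC[C@H](Br)C1(C)C | intermediate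
15 | methyl (1S,7R,10S)-10-bromo-7-hydroxy-4,11,11-trimethylbicyclo[5.4.0]undec-3-ene-1-carboxylate | COC(=O)[C@]12CC=C(C)CC[C@@]1(O)CC[C@H](Br)C2(C)C | intermediate
16 | (1S,7R,10S)-10-bromo-7-hydroxy-4,11,11-trimethylbicyclo[5.4.0]undec-3-ene-1-carboxylic acid | OC(=O)[C@]12CC=C(C)CC[C@@]1(O)CC[C@H](Br)C2(C)C | intermediate
17 | (1S,7R,10S)-10-bromo-4,11,11-trimethyl-12-oxatricyclo[5.4.1.0(1,7)]dodec-3-ene, oxirane oxygen cis to the C10 bromine (not isolated) | CC1=CC[C@@]23O[C@]2(CC1)CC[C@H](Br)C3(C)C | intermediate
18 | (4S,6S)-4-bromo-5,5,9-trimethylspiro[5.5]undec-8-en-1-one | O=C1CC[C@H](Br)C(C)(C)[C@@]12CCC(C)=CC2 | intermediate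
19 | (4S,6S)-4-bromo-5,5,9-trimethylspiro[5.5]undeca-1,8-dien-1-yl trifluoromethanesulfonate | O=S(=O)(OC1=CC[C@H](Br)C(C)(C)[C@@]12CCC(C)=CC2)C(F)(F)F | intermediate
20 | (4S,6R)-4-bromo-1,5,5,9-tetramethylspiro[5.5]undeca-1,8-diene (10-bromo-α-chamigrene) | CC1=CC[C@H](Br)C(C)(C)[C@@]12CCC(C)=CC2 | intermediate
21 | (2R,3R,6R,10S)-2,10-dibromo-3,7,11,11-tetramethylspiro[5.5]undec-7-en-3-ol | CC1=CC[C@H](Br)C(C)(C)[C@@]12CC[C@@](C)(O)[C@H](Br)C2 | target

**Step count and risks**

Total step count: 13. Longest linear sequence: 13 steps, from L-glutamic acid (6, 10 and 12 are used as purchased).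

Steps most likely to fail:

Step 5. O-alkylation back to the oxane ring or proton loss from the tertiary cation may outrun C–C bond formation, and a reversible bromonium/alkene interplay could erode the C10 configuration. The fallback sets out from lactone 5 and comes back at β-keto ester 9. Lactone 5 would be opened at its tertiary alkyl–oxygen bond with SOCl2 and catalytic ZnCl2 (55 °C), again with bromine participation, to (4S)-4-bromo-5-chloro-5-methylhexanoyl chloride F1. C-acylation of the magnesium enolate of potassium methyl malonate (MgCl2, Et3N, MeCN) and decarboxylation on acidic work-up would give methyl (6S)-6-bromo-7-chloro-7-methyl-3-oxooctanoate F2. Solvolysis of the tertiary chloride of F2 in (CF3)2CHOH at room temperature, a known way to release a configurationally defined bromonium ion from a vicinal bromochloride, would let the enol close ring A to 9.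

Step 10. Oxidation of the C2=C3 alkene at the anode, proton loss from the C6 cation, or failure of the hindered carboxylate to decarboxylate cleanly may prevent the cation from being formed at C6. The fallback sets out from acid 16 and comes back at spiro ketone 18. The tertiary hydroxyl would be silylated (TMSOTf, 2,6-lutidine; the silyl ester is cleaved on work-up) to (1S,7R,10S)-10-bromo-4,11,11-trimethyl-7-[(trimethylsilyl)oxy]bicyclo[5.4.0]undec-3-ene-1-carboxylic acid F3. Its acid chloride would be converted with sodium 2-sulfanylidenepyridin-1(2H)-olate into the thiohydroxamate ester 2-sulfanylidenepyridin-1(2H)-yl (1S,7R,10S)-10-bromo-4,11,11-trimethyl-7-[(trimethylsilyl)oxy]bicyclo[5.4.0]undec-3-ene-1-carboxylate F4. Visible-light Barton decarboxylation would give the tertiary sulfide 2-{[(7R,10S)-10-bromo-4,11,11-trimethyl-7-[(trimethylsilyl)oxy]bicyclo[5.4.0]undec-3-en-1-yl]sulfanyl}pyridine F5. Methylation with MeOTf (CH2Cl2, −40 to 0 °C) would turn the sulfide into a leaving group whose departure triggers the same 1,2-shift of C5 with loss of the silyl group (semipinacol rearrangement of a β-silyloxy sulfide) to give 18.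

Step 13. Poor facial selectivity in bromonium formation may put the bromine on the face syn to C7 and give the C2/C3 diastereomer. The fallback sets out from diene 20 and comes back at target 21, and turns the same facial preference to advantage. Epoxidation with 3-chloroperoxybenzoic acid (CH2Cl2, NaHCO3, 0 °C) would place the oxygen on the face that electrophiles prefer and give (2S,3R,6R,10S)-10-bromo-2,3-epoxy-3,7,11,11-tetramethylspiro[5.5]undec-7-ene F6. Opening with Li2NiBr4 (THF, 0 °C) at the secondary C2 with inversion would deliver bromine from the opposite face and leave the tertiary C3 hydroxyl in place.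

Further compounds
F1 | step 5 | (4S)-4-bromo-5-chloro-5-methylhexanoyl chloride | ClC(=O)CC[C@H](Br)C(C)(C)Cl
F2 | step 5 | methyl (6S)-6-bromo-7-chloro-7-methyl-3-oxooctanoate | COC(=O)CC(=O)CC[C@H](Br)C(C)(C)Cl
F3 | step 10 | (1S,7R,10S)-10-bromo-4,11,11-trimethyl-7-[(trimethylsilyl)oxy]bicyclo[5.4.0]undec-3-ene-1-carboxylic acid | OC(=O)[C@]12CC=C(C)CC[C@@]1(O[Si](C)(C)C)CC[C@H](Br)C2(C)C
F4 | step 10 | 2-sulfanylidenepyridin-1(2H)-yl (1S,7R,10S)-10-bromo-4,11,11-trimethyl-7-[(trimethylsilyl)oxy]bicyclo[5.4.0]undec-3-ene-1-carboxylate | S=C1C=CC=CN1OC(=O)[C@]12CC=C(C)CC[C@@]1(O[Si](C)(C)C)CC[C@H](Br)C2(C)C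
F5 | step 10 | 2-{[(7R,10S)-10-bromo-4,11,11-trimethyl-7-[(trimethylsilyl)oxy]bicyclo[5.4.0]undec-3-en-1-yl]sulfanyl}pyridine (C1 epimers) | c1ccc(nc1)SC12CC=C(C)CC[C@@]1(O[Si](C)(C)C)CC[C@H](Br)C2(C)C
F6 | step 13 | (2S,3R,6R,10S)-10-bromo-2,3-epoxy-3,7,11,11-tetramethylspiro[5.5]undec-7-ene | CC1=CC[C@H](Br)C(C)(C)[C@@]12CC[C@@]3(C)O[C@H]3C2
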